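**Retrosynthetic overview**

- The cinnamyl alkene comes last, by cross-metathesis on an allyl group, and the benzylic carbinol comes from a CBS reduction of an aryl ketone. Both the ketone and the aldehyde behind the allyl group arise from ozonolysis of one C=C bond of a bicyclic aryl-alkene, whose aryl group is put on by Suzuki coupling of an enol triflate.
- Key disconnection: in the bicyclic ketone (a 2-aryl-3-oxabicyclo[3.3.1]nonan-6-one) the oxane bond between the ring O–CH2 carbon and the ring carbon next to the carbonyl is cut. This gives the methoxymethyl ether of an (R)-aryl(4-oxocyclohexyl)methanol; forward, the ketone's enol carbon attacks an O=CH2+ oxocarbenium carbon.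
- Enabling feature: in the oxane (O1, C2–C6) the aryl on C2 and the chains on C3 and C5 are all cis. The CH2–CH= of the C3 chain and the carbinol carbon on C5 close, with C3, C4 and C5, a six-membered carbocycle, and that ring is a mirror-symmetric 4-substituted cyclohexanone. C3 is therefore no stereocentre before the key step; the chains become a 1,3-diaxial bridge and the C2 aryl sits equatorial. An open-chain precursor would instead close through an all-equatorial chair to the 2,3-trans isomer.
- The key-step precursor comes from a CBS reduction of the aryl ketone made from a Weinreb amide and an ester-bearing arylmagnesium reagent.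
- Ring order: the cyclohexanone is bought, the oxane is closed onto it in step 6, and the carbocycle is cut in step 9. C2 is set by catalysis, C3 and C5 are relayed from it in step 6, and the carbinol is set by catalyst control.

Key step: step 6

**Route**

Step 1
Reactants: 1 4-iodophenol
Product: 2 4-iodophenyl pivalate
Conditions: t-BuCOCl, Et3N, DMAP (cat.), CH2Cl2, 0 °C → rt
Reagents that add atoms: pivaloyl chloride, CC(C)(C)C(Cl)=O
Why: O-acylation of the phenol; the pivalate has no enolizable hydrogens, should survive the magnesium reagent of step 2 at low temperature, and makes the aryl ring electron-poor enough to keep the benzylic C–O bond of later intermediates from ionizing.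

Step 2
Reactants: 2 4-iodophenyl pivalate; 3 N-methoxy-N-methyl-1,4-dioxaspiro[4.5]decane-8-carboxamide
Product: 5 4-(1,4-dioxaspiro[4.5]decane-8-carbonyl)phenyl pivalate, via arylmagnesium chloride 4 (not isolated)
Conditions: i-PrMgCl·LiCl, THF, −30 °C; then 3, −30 → 0 °C; aq. NH4Cl
Reagents that add atoms: none
Why: Iodine–magnesium exchange gives an ester-tolerant arylmagnesium reagent whose addition to the Weinreb amide stops at the chelated tetrahedral adduct, so the ketone is released only on work-up (Weinreb ketone synthesis).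

Step 3
Reactants: 5 4-(1,4-dioxaspiro[4.5]decane-8-carbonyl)phenyl pivalate
Product: 6 4-[(R)-1,4-dioxaspiro[4.5]decan-8-yl(hydroxy)methyl]phenyl pivalate
Conditions: 2-methyl-CBS-oxazaborolidine (10 mol %, antipode chosen for the (R)-carbinol), BH3·SMe2, THF, −20 °C; MeOH
Reagents that add atoms: none
Why: CBS reduction: the catalyst–borane complex binds the ketone with the aryl group as the large and the cyclohexyl carbon as the small substituent, so the catalyst enantiomer decides the face, and the one chosen should give the (R)-carbinol; this is the only stereocentre set by catalysis before the key step.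

Step 4
Reactants: 6 4-[(R)-1,4-dioxaspiro[4.5]decan-8-yl(hydroxy)methyl]phenyl pivalate
Product: 7 4-[(R)-1,4-dioxaspiro[4.5]decan-8-yl(methoxymethoxy)methyl]phenyl pivalate
Conditions: MeOCH2Cl, i-Pr2NEt, n-Bu4NI (cat.), CH2Cl2, 0 → 40 °C
Reagents that add atoms: chloromethyl methyl ether, COCCl
Why: O-alkylation of the alcohol with the reactive α-chloro ether installs the formaldehyde acetal whose CH2 becomes the ring O–CH2 carbon; the amine base leaves ketal and pivalate untouched.

Step 5
Reactants: 7 4-[(R)-1,4-dioxaspiro[4.5]decan-8-yl(methoxymethoxy)methyl]phenyl pivalate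
Product: 8 4-[(R)-(methoxymethoxy)(4-oxocyclohexyl)methyl]phenyl pivalate
Conditions: pyridinium p-toluenesulfonate (cat.), acetone/H2O, 55 °C
Reagents that add atoms: water, O
Why: Acid-catalysed ketal hydrolysis; the dioxolane ketal is far more labile under these mild conditions than the methoxymethyl ether or the aryl pivalate, so the ketone is unmasked selectively.

Step 6
Reactants: 8 4-[(R)-(methoxymethoxy)(4-oxocyclohexyl)methyl]phenyl pivalate
Product: 11 4-[(1S,2R,5R)-6-oxo-3-oxabicyclo[3.3.1]nonan-2-yl]phenyl pivalate, via silyl enol ether 9 (not isolated), via oxocarbenium triflate 10 (not isolated)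
Conditions: Me3SiOTf (2.5 equiv), i-Pr2NEt (2.8 equiv), CH2Cl2 (0.02 M), −78 → −20 °C; then 1 M HCl, THF, 0 °C
Reagents that add atoms: none
Why: Me3SiOTf/i-Pr2NEt should convert the ketone into its trimethylsilyl enol ethers (on both α-sides, interconverting through the ketone and the ammonium triflate) and ionize the methoxymethyl acetal at its less hindered methoxy oxygen to the O=CH2+ oxocarbenium ion 10, whose carbon is then attacked by the enol carbon with return of Me3SiOTf. The closest known reaction type is the Mukaiyama aldol-type addition of silyl enol ethers to acetals with in-situ enol silane formation, and the carbocyclic counterpart is the intramolecular aldolization of 4-substituted cyclohexanones to bicyclo[3.3.1]nonanes. The oxane ring closes in a 6-(enolexo) mode, endo with respect to the C=O+ bond, through a chair in which the side chain sits axial on the cyclohexene half-chair. The two new stereocentres are the former C4 of the cyclohexanone (oxane C3) and the attacked α-carbon (oxane C5): their cis relation is forced by the 1,3-diaxial bridge of the bicyclo[3.3.1] frame, and which of the two diastereotopic α-carbons reacts is decided by the C2 stereocentre, whose aryl group takes the equatorial position of the chair oxane and so avoids the syn-axial hydrogen of the one-carbon bridge. The step needs this group selectivity (Curtin–Hammett over the two enol silanes) and ionization without loss of the benzylic C–O bond; the equatorial-aryl preference should secure the first, and the electron-poor pivaloyloxyphenyl ring together with the absence of any other π-nucleophile the second. Once the carbocycle is cut, equatorial aryl plus diaxial bridge is the all-cis 2,3,5-trisubstituted oxane of the target.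

Step 7
Reactants: 11 4-[(1S,2R,5R)-6-oxo-3-oxabicyclo[3.3.1]nonan-2-yl]phenyl pivalate
Product: 12 4-[(1S,2R,5R)-6-(trifluoromethylsulfonyloxy)-3-oxabicyclo[3.3.1]non-6-en-2-yl]phenyl pivalate
Conditions: KN(SiMe3)2, THF, −78 °C; PhNTf2, −78 → 0 °C
Reagents that add atoms: N-phenylbis(trifluoromethanesulfonimide), O=S(=O)(N(c1ccccc1)S(=O)(=O)C(F)(F)F)C(F)(F)F
Why: Deprotonation can occur only at the CH2 α-carbon because the other α-carbon is a bridgehead (Bredt's rule), and O-sulfonylation of the potassium enolate should give a single enol triflate; β-elimination of the ring oxygen is blocked for the same reason.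

Step 8
Reactants: 12 4-[(1S,2R,5R)-6-(trifluoromethylsulfonyloxy)-3-oxabicyclo[3.3.1]non-6-en-2-yl]phenyl pivalate; 13 [4-(tert-butyldimethylsilyloxy)phenyl]boronic acid
Product: 14 4-[(1S,2R,5S)-6-[4-(tert-butyldimethylsilyloxy)phenyl]-3-oxabicyclo[3.3.1]non-6-en-2-yl]phenyl pivalate
Conditions: Pd(PPh3)4 (5 mol %), K3PO4, 1,4-dioxane/H2O (10:1), 70 °C
Reagents that add atoms: none
Why: Suzuki–Miyaura coupling of the alkenyl triflate; Pd(PPh3)4 does not insert into the aryl pivalate C–O bond and the phosphate base should spare both phenol protecting groups.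

Step 9
Reactants: 14 4-[(1S,2R,5S)-6-[4-(tert-butyldimethylsilyloxy)phenyl]-3-oxabicyclo[3.3.1]non-6-en-2-yl]phenyl pivalate
Product: 15 4-[(2R,3R,5R)-5-[4-(tert-butyldimethylsilyloxy)benzoyl]-3-(2-oxoethyl)oxan-2-yl]phenyl pivalate
Conditions: O3, pyridine (3 equiv), CH2Cl2, −78 °C
Reagents that add atoms: ozone, [O-][O+]=O
Why: Ozonolysis of the only C=C bond cuts the temporary carbocycle; pyridine promotes direct breakdown of the carbonyl oxide, so ketone and aldehyde arise without a separate reduction and under conditions neither acidic nor basic enough to touch the now enolizable C5 centre.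

Step 10
Reactants: 15 4-[(2R,3R,5R)-5-[4-(tert-butyldimethylsilyloxy)benzoyl]-3-(2-oxoethyl)oxan-2-yl]phenyl pivalate
Product: 16 4-[(2R,3S,5R)-5-[4-(tert-butyldimethylsilyloxy)benzoyl]-3-(prop-2-enyl)oxan-2-yl]phenyl pivalate
Conditions: Ph3PCH3Br, KN(SiMe3)2, THF, 0 °C; then 15, −78 → 0 °C
Reagents that add atoms: methyltriphenylphosphonium bromide, C[P+](c1ccccc1)(c1ccccc1)c1ccccc1.[Br-]
Why: Wittig methylenation; the ylide should react with the aldehyde much faster than with the hindered α-branched aryl ketone and is not basic enough to enolize that ketone appreciably at low temperature.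

Step 11
Reactants: 16 4-[(2R,3S,5R)-5-[4-(tert-butyldimethylsilyloxy)benzoyl]-3-(prop-2-enyl)oxan-2-yl]phenyl pivalate
Product: 17 4-[(2R,3S,5R)-5-[(R)-[4-(tert-butyldimethylsilyloxy)phenyl](hydroxy)methyl]-3-(prop-2-enyl)oxan-2-yl]phenyl pivalate
Conditions: 2-methyl-CBS-oxazaborolidine (1 equiv, using the enantiomer that gives the (R)-carbinol), catecholborane, toluene, −78 °C; pH 7 buffer
Reagents that add atoms: none
Why: CBS reduction under catalyst control (aryl large, ring carbon small) should give the (R)-carbinol, and catecholborane as hydride source does not hydroborate the terminal alkene at this temperature.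

Step 12
Reactants: 17 4-[(2R,3S,5R)-5-[(R)-[4-(tert-butyldimethylsilyloxy)phenyl](hydroxy)methyl]-3-(prop-2-enyl)oxan-2-yl]phenyl pivalate; 18 4-ethenylphenyl acetate
Product: 19 4-[(2R,3S,5R)-3-[(E)-3-(4-acetoxyphenyl)prop-2-enyl]-5-[(R)-[4-(tert-butyldimethylsilyloxy)phenyl](hydroxy)methyl]oxan-2-yl]phenyl pivalate
Conditions: 18 (4 equiv), second-generation Grubbs catalyst RuCl2(=CHPh)(H2IMes)(PCy3) (5 mol %), CH2Cl2, 40 °C
Reagents that add atoms: none
Why: Olefin cross-metathesis between the monosubstituted allyl alkene and an excess of the styrene; the ruthenium carbene tolerates the free alcohol and the thermodynamically favoured (E)-styrenyl alkene should form with loss of ethylene.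

Step 13
Reactants: 19 4-[(2R,3S,5R)-3-[(E)-3-(4-acetoxyphenyl)prop-2-enyl]-5-[(R)-[4-(tert-butyldimethylsilyloxy)phenyl](hydroxy)methyl]oxan-2-yl]phenyl pivalate
Product: 20 4-[(E)-3-[(2R,3S,5R)-5-[(R)-hydroxy(4-hydroxyphenyl)methyl]-2-(4-hydroxyphenyl)oxan-3-yl]prop-1-enyl]phenol
Conditions: K2CO3 (3 equiv), MeOH, 0 °C → rt; pH 7 buffer
Reagents that add atoms: none
Why: Methanolysis by methoxide from K2CO3 cleaves the two aryl esters and the aryl silyl ether (phenoxide leaving groups) at room temperature, where neither the p-hydroxybenzyl ether at C2 nor the p-hydroxybenzyl alcohol should ionize, and the neutral work-up avoids acid-promoted epimerization at C2.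

**Compound list**

1 | 4-iodophenol | Oc1ccc(I)cc1 | starting material
2 | 4-iodophenyl pivalate | CC(C)(C)C(=O)Oc1ccc(I)cc1 | intermediate
3 | N-methoxy-N-methyl-1,4-dioxaspiro[4.5]decane-8-carboxamide | CON(C)C(=O)C1CCC2(CC1)OCCO2 | starting material
4 | [4-(pivaloyloxy)phenyl]magnesium chloride (LiCl complex) | CC(C)(C)C(=O)Oc1ccc([Mg]Cl)cc1 | intermediate (not isolated)
5 | 4-(1,4-dioxaspiro[4.5]decane-8-carbonyl)phenyl pivalate | CC(C)(C)C(=O)Oc1ccc(cc1)C(=O)C1CCC2(CC1)OCCO2 | intermediate
6 | 4-[(R)-1,4-dioxaspiro[4.5]decan-8-yl(hydroxy)methyl]phenyl pivalate | CC(C)(C)C(=O)Oc1ccc(cc1)[C@H](O)C1CCC2(CC1)OCCO2 | intermediate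
7 | 4-[(R)-1,4-dioxaspiro[4.5]decan-8-yl(methoxymethoxy)methyl]phenyl pivalate | CC(C)(C)C(=O)Oc1ccc(cc1)[C@H](OCOC)C1CCC2(CC1)OCCO2 | intermediate
8 | 4-[(R)-(methoxymethoxy)(4-oxocyclohexyl)methyl]phenyl pivalate | CC(C)(C)C(=O)Oc1ccc(cc1)[C@H](OCOC)C1CCC(=O)CC1 | intermediate
9 | 4-[(R)-(methoxymethoxy)[(1S)-4-(trimethylsilyloxy)cyclohex-3-en-1-yl]methyl]phenyl pivalate (the enol silane regioisomer that cyclizes) | CC(C)(C)C(=O)Oc1ccc(cc1)[C@H](OCOC)[C@@H]1CC=C(O[Si](C)(C)C)CC1 | intermediate (not isolated)
10 | methylidene{(R)-[4-(pivaloyloxy)phenyl][(1S)-4-(trimethylsilyloxy)cyclohex-3-en-1-yl]methyl}oxonium triflate | CC(C)(C)C(=O)Oc1ccc(cc1)[C@H]([O+]=C)[C@@H]1CC=C(O[Si](C)(C)C)CC1.[O-]S(=O)(=O)C(F)(F)F | intermediate (not isolated)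
11 | 4-[(1S,2R,5R)-6-oxo-3-oxabicyclo[3.3.1]nonan-2-yl]phenyl pivalate (aryl equatorial on the chair oxane) | CC(C)(C)C(=O)Oc1ccc(cc1)[C@@H]1OC[C@@H]2C(=O)CC[C@H]1C2 | intermediate
12 | 4-[(1S,2R,5R)-6-(trifluoromethylsulfonyloxy)-3-oxabicyclo[3.3.1]non-6-en-2-yl]phenyl pivalate | CC(C)(C)C(=O)Oc1ccc(cc1)[C@@H]1OC[C@@H]2C(OS(=O)(=O)C(F)(F)F)=CC[C@H]1C2 | intermediate
13 | [4-(tert-butyldimethylsilyloxy)phenyl]boronic acid | CC(C)(C)[Si](C)(C)Oc1ccc(cc1)B(O)O | starting material
14 | 4-[(1S,2R,5S)-6-[4-(tert-butyldimethylsilyloxy)phenyl]-3-oxabicyclo[3.3.1]non-6-en-2-yl]phenyl pivalate | CC(C)(C)C(=O)Oc1ccc(cc1)[C@@H]1OC[C@@H]2C(=CC[C@H]1C2)c1ccc(O[Si](C)(C)C(C)(C)C)cc1 | intermediate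
15 | 4-[(2R,3R,5R)-5-[4-(tert-butyldimethylsilyloxy)benzoyl]-3-(2-oxoethyl)oxan-2-yl]phenyl pivalate (2,3,5-all-cis) | CC(C)(C)C(=O)Oc1ccc(cc1)[C@@H]1OC[C@H](C(=O)c2ccc(O[Si](C)(C)C(C)(C)C)cc2)C[C@@H]1CC=O | intermediate
16 | 4-[(2R,3S,5R)-5-[4-(tert-butyldimethylsilyloxy)benzoyl]-3-(prop-2-enyl)oxan-2-yl]phenyl pivalate | CC(C)(C)C(=O)Oc1ccc(cc1)[C@@H]1OC[C@H](C(=O)c2ccc(O[Si](C)(C)C(C)(C)C)cc2)C[C@@H]1CC=C | intermediate
17 | 4-[(2R,3S,5R)-5-[(R)-[4-(tert-butyldimethylsilyloxy)phenyl](hydroxy)methyl]-3-(prop-2-enyl)oxan-2-yl]phenyl pivalate | CC(C)(C)C(=O)Oc1ccc(cc1)[C@@H]1OC[C@H]([C@@H](O)c2ccc(O[Si](C)(C)C(C)(C)C)cc2)C[C@@H]1CC=C | intermediate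
18 | 4-ethenylphenyl acetate (4-acetoxystyrene) | CC(=O)Oc1ccc(C=C)cc1 | starting material
19 | 4-[(2R,3S,5R)-3-[(E)-3-(4-acetoxyphenyl)prop-2-enyl]-5-[(R)-[4-(tert-butyldimethylsilyloxy)phenyl](hydroxy)methyl]oxan-2-yl]phenyl pivalate | CC(C)(C)C(=O)Oc1ccc(cc1)[C@@H]1OC[C@H]([C@@H](O)c2ccc(O[Si](C)(C)C(C)(C)C)cc2)C[C@@H]1C/C=C/c1ccc(OC(C)=O)cc1 | intermediate
20 | 4-[(E)-3-[(2R,3S,5R)-5-[(R)-hydroxy(4-hydroxyphenyl)methyl]-2-(4-hydroxyphenyl)oxan-3-yl]prop-1-enyl]phenol | Oc1ccc(cc1)[C@@H]1OC[C@H]([C@@H](O)c2ccc(O)cc2)C[C@@H]1C/C=C/c1ccc(O)cc1 | target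

**Summary**

Total step count: 13. Longest linear sequence: 13 steps (1 → 20); compounds 3, 13 and 18 enter as bought building blocks.

Steps most likely to fail:

1. Step 6. The two enol silanes may not interconvert fast enough, so that part of the material closes through the axial-aryl transition state (loss of group selectivity), or the acetal may ionize at the inner oxygen with loss of the methoxymethyl group. The fallback sets out from 8 and comes back at 14. 4-(tert-Butyldimethylsilyloxy)phenyllithium (from the aryl bromide and n-BuLi) with CeCl3 in THF at −78 °C is added to the ketone of 8 to give the tertiary benzylic alcohol F1 (cis/trans mixture, both usable). Me3SiOTf (2.2 equiv, CH2Cl2, −78 → −40 °C) then ionizes the tertiary alcohol to the aryl-cyclohexenyl ether F2 and its double-bond regioisomer, which interconvert through the tertiary benzylic cation, and ionizes the acetal. Prins closure of the styrene carbon of F2 onto the O=CH2+ carbon and loss of a proton should give 14 with the same equatorial-aryl bias, and steps 7 and 8 fall away.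

2. Step 10. The ylide or residual base may enolize the β-alkoxy aryl ketone, which would epimerize C5 or open the oxane by β-elimination. The fallback sets out from 15 and comes back at 19. Takai olefination (CrCl2, CHI3, THF, 0 °C), which is non-basic and aldehyde-selective, gives the (E)-vinyl iodide ketone F3. CBS reduction as in step 11 gives the vinyl iodide carbinol F4. Suzuki–Miyaura coupling of F4 with 4-acetoxyphenylboronic acid (Pd(PPh3)4, K3PO4, 1,4-dioxane, 50 °C) gives 19, so both the ylide and the metathesis are avoided.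

3. Step 11. Facial selectivity may be poor if the resident stereocentres oppose the catalyst. The fallback sets out from 14 and comes back at 17, and takes the carbinol configuration from the rigid bicycle instead. Hydroboration–oxidation of 14 (BH3·THF, 0 °C; NaBO3) from the exo face gives the bicyclic alcohol F5 with the aryl group equatorial. Dess–Martin periodinane gives the α-aryl ketone F6. Baeyer–Villiger oxidation (m-CPBA, NaHCO3, CH2Cl2), with migration of the benzylic carbon and retention of its configuration, gives the bridged lactone F7. i-Bu2AlH (1.1 equiv, CH2Cl2, −78 °C) gives the lactol F8, and Wittig methylenation (Ph3P=CH2, THF) opens F8 to 17. No enolizable ketone next to C5 is formed on this path.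

**Further compounds**

F1 | step 6 | 4-[(R)-[4-[4-(tert-butyldimethylsilyloxy)phenyl]-4-hydroxycyclohexyl](methoxymethoxy)methyl]phenyl pivalate (cis/trans mixture) | CC(C)(C)C(=O)Oc1ccc(cc1)[C@H](OCOC)C1CCC(O)(CC1)c1ccc(O[Si](C)(C)C(C)(C)C)cc1
F2 | step 6 | 4-[(R)-[(1S)-4-[4-(tert-butyldimethylsilyloxy)phenyl]cyclohex-3-en-1-yl](methoxymethoxy)methyl]phenyl pivalate | CC(C)(C)C(=O)Oc1ccc(cc1)[C@H](OCOC)[C@@H]1CC=C(CC1)c1ccc(O[Si](C)(C)C(C)(C)C)cc1
F3 | step 10 | (E)-vinyl iodide ketone: 15 with CH2–CH=O replaced by CH2–CH=CHI, configuration as in 15 | CC(C)(C)C(=O)Oc1ccc(cc1)[C@@H]1OC[C@H](C(=O)c2ccc(O[Si](C)(C)C(C)(C)C)cc2)C[C@@H]1C/C=C/I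
F4 | step 10 | (E)-vinyl iodide (R)-carbinol: 17 with CH=CH2 replaced by CH=CHI | CC(C)(C)C(=O)Oc1ccc(cc1)[C@@H]1OC[C@H]([C@@H](O)c2ccc(O[Si](C)(C)C(C)(C)C)cc2)C[C@@H]1C/C=C/I
F5 | step 11 | 4-{(2R)-6-[4-(tert-butyldimethylsilyloxy)phenyl]-7-hydroxy-3-oxabicyclo[3.3.1]nonan-2-yl}phenyl pivalate (aryl equatorial, hydroxyl trans to it) | CC(C)(C)C(=O)Oc1ccc(cc1)[C@@H]1OC[C@@H]2[C@H](c3ccc(O[Si](C)(C)C(C)(C)C)cc3)[C@@H](O)C[C@H]1C2
F6 | step 11 | 4-{(2R)-6-[4-(tert-butyldimethylsilyloxy)phenyl]-7-oxo-3-oxabicyclo[3.3.1]nonan-2-yl}phenyl pivalate (aryl equatorial) | CC(C)(C)C(=O)Oc1ccc(cc1)[C@@H]1OC[C@@H]2[C@H](c3ccc(O[Si](C)(C)C(C)(C)C)cc3)C(=O)C[C@H]1C2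
F7 | step 11 | bridged seven-membered lactone from oxygen insertion between the aryl-bearing carbon and the carbonyl of F6 (configuration retained) | CC(C)(C)C(=O)Oc1ccc(cc1)[C@@H]1OC[C@@H]2[C@H](c3ccc(O[Si](C)(C)C(C)(C)C)cc3)OC(=O)C[C@H]1C2
F8 | step 11 | lactol from F7 (mixture at the hemiacetal carbon) | CC(C)(C)C(=O)Oc1ccc(cc1)[C@@H]1OC[C@@H]2[C@H](c3ccc(O[Si](C)(C)C(C)(C)C)cc3)OC(O)C[C@H]1C2
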